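## Retrosynthetic overview

1. Teferin 26 ⇒ acylation of the C6 hydroxyl of diol 22 with O-acetylvanillic acid 24. 22 ⇒ hydroxy enone 21 ⇒ hydroxy dienone 19 (C6 carbinol by C4–OH-directed reduction, C8=C9 by 1,6-reduction).
2. 19 ⇒ methoxy cycloheptatriene 17 ⇒ azulenone 15: the C6 ketone is carried as a methyl enol ether and the C2 carbonyl is removed by Wolff–Kishner reduction.
3. Feature and key disconnection: ring atoms C5–C10 (oxygen on C6, methyl on C8) are a 2-methoxy-4-methylphenyl ring into whose C5–C10 bond the quaternary carbon C1 with its methyl group is inserted. Hence 15 ⇒ α-methyl diazoketone 13 (bonds C1–C5 and C1–C10).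
4. 13 ⇒ silyloxy acid 11 ⇒ (R)-1,3-diol 7 ⇒ Sharpless epoxidation and Red-Al opening of (Z)-allylic alcohol 5 ⇒ enol triflate 2 + arylboronic acid 3.
5. Ring order: the benzene ring is bought; the five-membered ring (carbene addition) and the seven-membered ring (norcaradiene opening) form together in step 9; no ring is made later.

Key step: step 9

Remark on numbering: C1–C10 are daucane positions (C1 methyl-bearing fusion carbon, C2/C3 CH2, C4 isopropyl carbinol, C5 fusion CH, C6 acyloxy carbon, C7, C8 methyl-bearing, C9, C10).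
Assumption: diazoethane is not sold; it is made just before use from N-ethyl-N-nitrosourea and aqueous KOH and handled as a cold ether solution behind a shield.

## Route

Step 1
Reactants: 1 ethyl 4-methyl-3-oxopentanoate
Product: 2 ethyl (2Z)-4-methyl-3-{[(trifluoromethyl)sulfonyl]oxy}pent-2-enoate
Conditions: Tf2O (1.2 equiv), aq. LiOH, toluene, 5–10 °C
Reagents that add atoms: trifluoromethanesulfonic anhydride, O=S(=O)(OS(=O)(=O)C(F)(F)F)C(F)(F)F
Why: O-triflation of the lithium-chelated Z-enolate of a β-keto ester (enol triflate formation) should place the triflate cis to the ester.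

Step 2
Reactants: 2 ethyl (2Z)-4-methyl-3-{[(trifluoromethyl)sulfonyl]oxy}pent-2-enoate; 3 (2-methoxy-4-methylphenyl)boronic acid
Product: 4 ethyl (2Z)-3-(2-methoxy-4-methylphenyl)-4-methylpent-2-enoate
Conditions: Pd(OAc)2 (3 mol%), SPhos (6 mol%), K3PO4, THF/H2O, 40 °C
Reagents that add atoms: none
Why: Suzuki–Miyaura coupling of an activated vinyl triflate proceeds with retention, so the aryl group ends cis to the ester, the geometry the epoxidation needs.

Step 3
Reactants: 4 ethyl (2Z)-3-(2-methoxy-4-methylphenyl)-4-methylpent-2-enoate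
Product: 5 (2Z)-3-(2-methoxy-4-methylphenyl)-4-methylpent-2-en-1-ol
Conditions: DIBAL-H (2.5 equiv), CH2Cl2, −78 → 0 °C; Rochelle salt work-up
Reagents that add atoms: none
Why: DIBAL-H 1,2-reduction of the enoate gives the allylic alcohol without touching the trisubstituted alkene or its geometry.

Step 4
Reactants: 5 (2Z)-3-(2-methoxy-4-methylphenyl)-4-methylpent-2-en-1-ol
Product: 6 [(2S,3R)-3-(2-methoxy-4-methylphenyl)-3-(propan-2-yl)oxiran-2-yl]methanol
Conditions: Ti(Oi-Pr)4 (0.2 equiv), L-(+)-diisopropyl tartrate (0.25 equiv), t-BuOOH (2 equiv, decane), 4 Å MS, CH2Cl2, −20 °C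
Reagents that add atoms: tert-butyl hydroperoxide, CC(C)(C)OO
Why: Sharpless asymmetric epoxidation: the L-(+)-tartrate catalyst should epoxidise this Z-configured 3,3-disubstituted allylic alcohol on the face that gives (2S,3R), as with nerol, which fixes the tertiary benzylic C–O centre (later C4, R); the catalytic, sieve-dried protocol is chosen to spare the acid-labile epoxide, and the enantiomeric purity is to be checked and, if needed, raised by crystallising diol 7.

Step 5
Reactants: 6 [(2S,3R)-3-(2-methoxy-4-methylphenyl)-3-(propan-2-yl)oxiran-2-yl]methanol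
Product: 7 (3R)-3-(2-methoxy-4-methylphenyl)-4-methylpentane-1,3-diol
Conditions: Red-Al (2.5 equiv), THF, 0 °C → rt
Reagents that add atoms: none
Why: Regioselective reductive opening of a 2,3-epoxy alcohol: the aluminate bound to the primary alkoxide delivers hydride to C2, so the tertiary C–O bond and its configuration stay untouched.

Step 6
Reactants: 7 (3R)-3-(2-methoxy-4-methylphenyl)-4-methylpentane-1,3-diol
Product: 9 (3R)-3-hydroxy-3-(2-methoxy-4-methylphenyl)-4-methylpentanoic acid, via hydroxy aldehyde 8 (not isolated)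
Conditions: TEMPO (0.2 equiv), PhI(OAc)2 (2.5 equiv), MeCN/aq. pH 7 buffer, rt
Reagents that add atoms: water, O
Why: Oxoammonium (TEMPO/PhI(OAc)2) oxidation takes only the primary alcohol through the aldehyde hydrate to the acid; the tertiary alcohol cannot be oxidised and the chlorine-free oxidant spares the anisole ring.

Step 7
Reactants: 9 (3R)-3-hydroxy-3-(2-methoxy-4-methylphenyl)-4-methylpentanoic acid
Product: 11 (3R)-3-[(tert-butyldimethylsilyl)oxy]-3-(2-methoxy-4-methylphenyl)-4-methylpentanoic acid, via silyl ester 10 (not isolated)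
Conditions: TBSOTf (3 equiv), 2,6-lutidine (5 equiv), CH2Cl2, 0 °C → rt; then AcOH/THF/H2O, rt
Reagents that add atoms: tert-butyldimethylsilyl trifluoromethanesulfonate, CC(C)(C)[Si](C)(C)OS(=O)(=O)C(F)(F)F
Why: The silyl triflate with a hindered base silylates the hindered tertiary alcohol and the acid, and the labile silyl ester is then hydrolysed selectively by aqueous acetic acid while the tertiary silyl ether stays.

Step 8
Reactants: 11 (3R)-3-[(tert-butyldimethylsilyl)oxy]-3-(2-methoxy-4-methylphenyl)-4-methylpentanoic acid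
Product: 13 (5R)-5-[(tert-butyldimethylsilyl)oxy]-2-diazo-5-(2-methoxy-4-methylphenyl)-6-methylheptan-3-one, via acid chloride 12 (not isolated)
Conditions: 1-chloro-N,N,2-trimethylprop-1-en-1-amine (1.2 equiv), CH2Cl2, 0 °C → rt; then CH3CHN2 (3 equiv), Et2O, −20 → 0 °C
Reagents that add atoms: diazoethane, CC=[N+]=[N-]
Why: The chloroenamine makes the acid chloride under neutral conditions (no HCl at the acid-labile benzylic silyl ether), and acylation of excess diazoethane (Arndt–Eistert-type diazoketone synthesis) gives the α-methyl diazoketone, a second equivalent taking up the HCl.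

Step 9
Reactants: 13 (5R)-5-[(tert-butyldimethylsilyl)oxy]-2-diazo-5-(2-methoxy-4-methylphenyl)-6-methylheptan-3-one
Product: 15 (3R,8aR)-3-[(tert-butyldimethylsilyl)oxy]-4-methoxy-6,8a-dimethyl-3-(propan-2-yl)-3,8a-dihydroazulen-1(2H)-one, via norcaradiene 14 (not isolated)
Conditions: Rh2(OAc)4 (1 mol%), CH2Cl2, 40 °C, slow addition of 13 at high dilution
Reagents that add atoms: none
Why: Loss of N2 gives a rhodium carbenoid at C1 that adds to the unsubstituted ipso–ortho bond C5–C10 of the electron-rich ring to give norcaradiene 14, whose 6π-disrotatory opening of the C5–C10 bond gives cycloheptatriene 15; this is the intramolecular Buchner reaction of 1-diazo-4-arylbutan-2-ones, known also for α-methyl diazoketones that give 8a-methylazulenones. The cyclopentanone closes by intramolecular [2+1] carbene addition (C1–C5, with C1–C10 completing the cyclopropane) and the seven-membered ring arises by electrocyclic ring expansion of the benzene ring; because C1 carries no hydrogen the triene cannot drift by 1,5-hydrogen shift. The new quaternary centre C1 is controlled by C4: with the tether over the C5–C10 bond the small silyloxy group takes the in-plane (inside) position beside the ortho methoxy group and the isopropyl group lies anti to the incoming carbenoid, which should place the C1 methyl cis to the C4 oxygen (1R in daucane terms). The step needs addition at C5–C10 and not at the methoxy-bearing C5–C6 bond (secured by the methoxy substituent and the in-plane demand just named), aromatic addition in preference to 1,5-C–H insertion at the isopropyl methine, attack on the silyloxy oxygen or 1,2-hydride shift (secured by the electron-rich ring, the hindered and weakly basic tertiary OTBS oxygen, the primary C–H bonds of the methyl group and slow addition), and one face at C1 (secured by C4, with a Cu(I)–bis(oxazoline) catalyst of matched sense in reserve).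

Step 10
Reactants: 15 (3R,8aR)-3-[(tert-butyldimethylsilyl)oxy]-4-methoxy-6,8a-dimethyl-3-(propan-2-yl)-3,8a-dihydroazulen-1(2H)-one
Product: 17 tert-butyl{[(1R,3aR)-8-methoxy-3a,6-dimethyl-1-(propan-2-yl)-1,2,3,3a-tetrahydroazulen-1-yl]oxy}dimethylsilane, via N-silyl hydrazone 16 (not isolated)
Conditions: TBSNHNHTBS (1.5 equiv), Sc(OTf)3 (0.01 mol%), neat, 23 → 60 °C; then KOt-Bu, t-BuOH, DMSO, 23 → 80 °C
Reagents that add atoms: none
Why: Wolff–Kishner reduction in its N-silylhydrazone variant removes the C2 carbonyl under non-acidic, anionic conditions, chosen because a C2 radical next to the divinyl-substituted C1 would rearrange and because the enol ether and silyl ether tolerate base.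

Step 11
Reactants: 17 tert-butyl{[(1R,3aR)-8-methoxy-3a,6-dimethyl-1-(propan-2-yl)-1,2,3,3a-tetrahydroazulen-1-yl]oxy}dimethylsilane
Product: 19 (3R,3aR,8aR)-3-hydroxy-6,8a-dimethyl-3-(propan-2-yl)-2,3,3a,8a-tetrahydroazulen-4(1H)-one, via silyloxy dienone 18 (not isolated)
Conditions: 0.5 M aq. HCl, THF, 0 °C; then 48% aq. HF, MeCN, 0 °C → rt
Reagents that add atoms: water, O
Why: Enol ether hydrolysis (C5 protonation, water adding to the C6 oxocarbenium ion) is much faster than ionisation of the silyl-protected C4–O bond, and HF then cleaves the tertiary silyl ether; C5 should be protonated anti to the C1 methyl and the silyloxy group, and the trans-fused hydroxy ketone, the only C5 epimer with a C4–OH···O=C6 hydrogen bond, is also the expected product of equilibration at this enolisable centre.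

Step 12
Reactants: 19 (3R,3aR,8aR)-3-hydroxy-6,8a-dimethyl-3-(propan-2-yl)-2,3,3a,8a-tetrahydroazulen-4(1H)-one
Product: 21 (3R,3aR,8aR)-3-hydroxy-6,8a-dimethyl-3-(propan-2-yl)-2,3,3a,5,8,8a-hexahydroazulen-4(1H)-one, via lithium dienolate 20 (not isolated)
Conditions: Li (2.5 equiv), NH3(l)/THF, t-BuOH (1 equiv), −78 °C; then solid NH4Cl
Reagents that add atoms: none
Why: Dissolving-metal 1,6-reduction of a linear dienone: two electrons and a proton at C10 give the extended dienolate, and kinetic protonation at the α-carbon C7 on quenching gives the deconjugated C8=C9 enone, as in the lithium–ammonia reduction of steroidal 4,6-dien-3-ones.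

Step 13
Reactants: 21 (3R,3aR,8aR)-3-hydroxy-6,8a-dimethyl-3-(propan-2-yl)-2,3,3a,5,8,8a-hexahydroazulen-4(1H)-one
Product: 22 (3R,3aS,4S,8aR)-6,8a-dimethyl-3-(propan-2-yl)-1,2,3,3a,4,5,8,8a-octahydroazulene-3,4-diol
Conditions: Me4NBH(OAc)3 (5 equiv), MeCN/AcOH (1:1), −30 → −20 °C
Reagents that add atoms: none
Why: Evans–Saksena hydroxyl-directed reduction: the C4 hydroxyl exchanges onto boron and delivers hydride through a six-membered transition state to the face of C6 on which it sits, which should put the C6 oxygen trans to the C4 oxygen (equatorial, H6 anti to H5), the 6S configuration of the target and also the more stable epimer.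

Step 14
Reactants: 23 vanillic acid
Product: 24 4-acetoxy-3-methoxybenzoic acid
Conditions: Ac2O (1.2 equiv), pyridine, 0 °C → rt; then H2O
Reagents that add atoms: acetic anhydride, CC(=O)OC(C)=O
Why: O-Acetylation of the phenol blocks self-acylation of the acid in the coupling step.

Step 15
Reactants: 22 (3R,3aS,4S,8aR)-6,8a-dimethyl-3-(propan-2-yl)-1,2,3,3a,4,5,8,8a-octahydroazulene-3,4-diol; 24 4-acetoxy-3-methoxybenzoic acid
Product: 25 (3R,3aS,4S,8aR)-3-hydroxy-6,8a-dimethyl-3-(propan-2-yl)-1,2,3,3a,4,5,8,8a-octahydroazulen-4-yl 4-acetoxy-3-methoxybenzoate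
Conditions: DCC (1.5 equiv), DMAP (0.5 equiv), CH2Cl2, rt
Reagents that add atoms: none
Why: Steglich esterification acylates the secondary C6 hydroxyl only, since the tertiary C4 hydroxyl is inert to the acylpyridinium intermediate.

Step 16
Reactants: 25 (3R,3aS,4S,8aR)-3-hydroxy-6,8a-dimethyl-3-(propan-2-yl)-1,2,3,3a,4,5,8,8a-octahydroazulen-4-yl 4-acetoxy-3-methoxybenzoate
Product: 26 teferin
Conditions: pyrrolidine (3 equiv), CH2Cl2, 0 °C → rt
Reagents that add atoms: none
Why: Aminolysis of the aryl acetate is far faster than attack on the hindered, electron-rich aroyl ester, so only the phenol is freed.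

## Compound list

1 | ethyl 4-methyl-3-oxopentanoate | CCOC(=O)CC(=O)C(C)C | starting material
2 | ethyl (2Z)-4-methyl-3-{[(trifluoromethyl)sulfonyl]oxy}pent-2-enoate (triflate cis to ester) | CCOC(=O)/C=C(\OS(=O)(=O)C(F)(F)F)C(C)C | intermediate
3 | (2-methoxy-4-methylphenyl)boronic acid | COc1cc(C)ccc1B(O)O | starting material
4 | ethyl (2Z)-3-(2-methoxy-4-methylphenyl)-4-methylpent-2-enoate (aryl cis to ester) | CCOC(=O)/C=C(\c1ccc(C)cc1OC)C(C)C | intermediate
5 | (2Z)-3-(2-methoxy-4-methylphenyl)-4-methylpent-2-en-1-ol | OC/C=C(\c1ccc(C)cc1OC)C(C)C | intermediate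
6 | [(2S,3R)-3-(2-methoxy-4-methylphenyl)-3-(propan-2-yl)oxiran-2-yl]methanol | OC[C@@H]1O[C@]1(C(C)C)c1ccc(C)cc1OC | intermediate
7 | (3R)-3-(2-methoxy-4-methylphenyl)-4-methylpentane-1,3-diol | OCC[C@@](O)(C(C)C)c1ccc(C)cc1OC | intermediate
8 | (3R)-3-hydroxy-3-(2-methoxy-4-methylphenyl)-4-methylpentanal (not isolated) | O=CC[C@@](O)(C(C)C)c1ccc(C)cc1OC | intermediate
9 | (3R)-3-hydroxy-3-(2-methoxy-4-methylphenyl)-4-methylpentanoic acid | OC(=O)C[C@@](O)(C(C)C)c1ccc(C)cc1OC | intermediate
10 | tert-butyldimethylsilyl (3R)-3-[(tert-butyldimethylsilyl)oxy]-3-(2-methoxy-4-methylphenyl)-4-methylpentanoate (not isolated) | CC(C)(C)[Si](C)(C)OC(=O)C[C@@](O[Si](C)(C)C(C)(C)C)(C(C)C)c1ccc(C)cc1OC | intermediate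
11 | (3R)-3-[(tert-butyldimethylsilyl)oxy]-3-(2-methoxy-4-methylphenyl)-4-methylpentanoic acid | OC(=O)C[C@@](O[Si](C)(C)C(C)(C)C)(C(C)C)c1ccc(C)cc1OC | intermediate
12 | (3R)-3-[(tert-butyldimethylsilyl)oxy]-3-(2-methoxy-4-methylphenyl)-4-methylpentanoyl chloride (not isolated) | ClC(=O)C[C@@](O[Si](C)(C)C(C)(C)C)(C(C)C)c1ccc(C)cc1OC | intermediate
13 | (5R)-5-[(tert-butyldimethylsilyl)oxy]-2-diazo-5-(2-methoxy-4-methylphenyl)-6-methylheptan-3-one | CC(=[N+]=[N-])C(=O)C[C@@](O[Si](C)(C)C(C)(C)C)(C(C)C)c1ccc(C)cc1OC | intermediate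
14 | norcaradiene valence isomer of 15 (cyclopropane C1–C5–C10, dienes C6=C7 and C8=C9; not isolated) | COC1=CC(C)=C[C@@H]2[C@@]3(C)C(=O)C[C@@](O[Si](C)(C)C(C)(C)C)(C(C)C)[C@@]123 | intermediate
15 | (3R,8aR)-3-[(tert-butyldimethylsilyl)oxy]-4-methoxy-6,8a-dimethyl-3-(propan-2-yl)-3,8a-dihydroazulen-1(2H)-one (angular methyl cis to the silyloxy group) | COC=1C=C(C)C=C[C@@]2(C)C(=O)C[C@@](O[Si](C)(C)C(C)(C)C)(C(C)C)C12 | intermediate
16 | N-(tert-butyldimethylsilyl)hydrazone of 15 at the ring carbonyl (not isolated) | COC=1C=C(C)C=C[C@@]2(C)C(=NN[Si](C)(C)C(C)(C)C)C[C@@](O[Si](C)(C)C(C)(C)C)(C(C)C)C12 | intermediate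
17 | tert-butyl{[(1R,3aR)-8-methoxy-3a,6-dimethyl-1-(propan-2-yl)-1,2,3,3a-tetrahydroazulen-1-yl]oxy}dimethylsilane | COC=1C=C(C)C=C[C@@]2(C)CC[C@@](O[Si](C)(C)C(C)(C)C)(C(C)C)C12 | intermediate
18 | (3R,3aR,8aR)-3-[(tert-butyldimethylsilyl)oxy]-6,8a-dimethyl-3-(propan-2-yl)-2,3,3a,8a-tetrahydroazulen-4(1H)-one (not isolated) | O=C1C=C(C)C=C[C@@]2(C)CC[C@@](O[Si](C)(C)C(C)(C)C)(C(C)C)[C@H]12 | intermediate
19 | (3R,3aR,8aR)-3-hydroxy-6,8a-dimethyl-3-(propan-2-yl)-2,3,3a,8a-tetrahydroazulen-4(1H)-one (trans-fused) | O=C1C=C(C)C=C[C@@]2(C)CC[C@@](O)(C(C)C)[C@H]12 | intermediate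
20 | lithium C6–C9 dienolate of 21 (not isolated) | [Li+].[O-]C1=CC(C)=CC[C@@]2(C)CC[C@@](O)(C(C)C)[C@H]12 | intermediate
21 | (3R,3aR,8aR)-3-hydroxy-6,8a-dimethyl-3-(propan-2-yl)-2,3,3a,5,8,8a-hexahydroazulen-4(1H)-one | O=C1CC(C)=CC[C@@]2(C)CC[C@@](O)(C(C)C)[C@H]12 | intermediate
22 | (3R,3aS,4S,8aR)-6,8a-dimethyl-3-(propan-2-yl)-1,2,3,3a,4,5,8,8a-octahydroazulene-3,4-diol (jaeschkeanadiol) | O[C@H]1CC(C)=CC[C@@]2(C)CC[C@@](O)(C(C)C)[C@H]12 | intermediate
23 | vanillic acid | COc1cc(C(=O)O)ccc1O | starting material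
24 | 4-acetoxy-3-methoxybenzoic acid | COc1cc(C(=O)O)ccc1OC(C)=O | intermediate
25 | (3R,3aS,4S,8aR)-3-hydroxy-6,8a-dimethyl-3-(propan-2-yl)-1,2,3,3a,4,5,8,8a-octahydroazulen-4-yl 4-acetoxy-3-methoxybenzoate | COc1cc(C(=O)O[C@H]2CC(C)=CC[C@@]3(C)CC[C@@](O)(C(C)C)[C@H]23)ccc1OC(C)=O | intermediate
26 | teferin, (3R,3aS,4S,8aR)-3-hydroxy-6,8a-dimethyl-3-(propan-2-yl)-1,2,3,3a,4,5,8,8a-octahydroazulen-4-yl 4-hydroxy-3-methoxybenzoate | COc1cc(C(=O)O[C@H]2CC(C)=CC[C@@]3(C)CC[C@@](O)(C(C)C)[C@H]23)ccc1O | target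

## Count and risks

Total step count: 16.
Longest linear sequence: 15 steps (steps 1–13, 15 and 16; step 14 is a one-step side branch).

Steps most likely to fail:

**Step 9.** What may go wrong: the carbenoid is consumed by 1,5-C–H insertion at the isopropyl methine or by attack on the silyloxy oxygen, or it adds to both faces of the C5–C10 bond. Fallback (sets out from 3, returns at 17): the ring expansion is run before the tertiary centre exists and the isopropyl group is added afterwards.
- Oxidative Heck coupling of 3 with ethyl acrylate (Pd(OAc)2, Cu(OAc)2, DMF) should give ethyl (2E)-3-(2-methoxy-4-methylphenyl)prop-2-enoate F1.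
- Copper-catalysed enantioselective β-borylation (CuCl, NaOt-Bu, Josiphos-type ligand, B2pin2, MeOH) gives the benzylic boronate F2, oxidised in the same flask (NaBO3) to the (R)-β-hydroxy ester F3.
- TBSCl/imidazole gives the silyl ether ester F4 and LiOH the silyloxy acid F5; the chloroenamine of step 8 gives the acid chloride F6 and diazoethane the diazoketone F7.
- Rh2(OAc)4 then gives, through the norcaradiene F8, the azulenone F9. Here the benzylic hydrogen takes the in-plane position beside the methoxy group, so the silyloxy group ends anti to the new methyl group and the secondary carbinol relays its configuration to C1.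
- Wolff–Kishner reduction as in step 10, through the N-silyl hydrazone F10, gives the silyloxy triene F11; TBAF gives the allylic alcohol F12 and MnO2 the vinylogous ester F13.
- i-PrMgCl/CeCl3 should add to the C4 carbonyl from the face opposite the C1 methyl group to give the tertiary alcohol F14, which TBSOTf/2,6-lutidine at −78 °C converts into 17.

**Step 10.** What may go wrong: incomplete condensation at the hindered C2 ketone, or base-induced isomerisation or rearrangement of the triene (the incipient C2 anion closing onto C10). Fallback (sets out from 15, returns at 21): the carbonyl is carried as an alcohol and removed by radical deoxygenation only after C1 has lost its vinyl neighbours.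
- NaBH4 in MeOH reduces 15 to the C2 alcohol F15 (either epimer serves).
- The acid treatment of step 11 gives, through the silyloxy dienone F16, the keto diol F17.
- Lithium in ammonia as in step 12 gives, through the lithium dienolate F18, the hydroxy enone F19.
- PhOC(S)Cl/pyridine/DMAP converts the secondary C2 hydroxyl (the tertiary one is inert) into the phenyl thionocarbonate F20.
- Barton–McCombie reduction (Bu3SnH, AIBN, toluene, 80 °C) gives 21.

**Step 11.** What may go wrong: loss of the C4 oxygen by β-elimination to the cross-conjugated trienone, or retro-aldol opening of the five-membered ring, once the free β-hydroxy ketone is exposed. Fallback (sets out from 17, returns at 22): the silyl ether is kept until C6 is no longer a ketone, so the β-hydroxy ketone is never formed.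
- Only the enol ether is hydrolysed (0.5 M aq. HCl, THF, 0 °C) and 18 is isolated.
- Lithium in ammonia as in step 12 gives, through the lithium dienolate F21, the silyloxy enone F22.
- The C6 ketone is then reduced under thermodynamic control (Li, NH3, EtOH, −78 °C) to the equatorial alcohol F23, which is the epimer wanted (H6 anti to H5, oxygen away from the axial C1 methyl).
- TBAF removes the silyl group to give 22.

## Further compounds

F1 | step 9 | ethyl (2E)-3-(2-methoxy-4-methylphenyl)prop-2-enoate | CCOC(=O)/C=C/c1ccc(C)cc1OC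
F2 | step 9 | ethyl (3R)-3-(2-methoxy-4-methylphenyl)-3-(4,4,5,5-tetramethyl-1,3,2-dioxaborolan-2-yl)propanoate | CCOC(=O)C[C@@H](B1OC(C)(C)C(C)(C)O1)c1ccc(C)cc1OC
F3 | step 9 | ethyl (3R)-3-hydroxy-3-(2-methoxy-4-methylphenyl)propanoate | CCOC(=O)C[C@@H](O)c1ccc(C)cc1OC
F4 | step 9 | ethyl (3R)-3-[(tert-butyldimethylsilyl)oxy]-3-(2-methoxy-4-methylphenyl)propanoate | CCOC(=O)C[C@@H](O[Si](C)(C)C(C)(C)C)c1ccc(C)cc1OC
F5 | step 9 | (3R)-3-[(tert-butyldimethylsilyl)oxy]-3-(2-methoxy-4-methylphenyl)propanoic acid | OC(=O)C[C@@H](O[Si](C)(C)C(C)(C)C)c1ccc(C)cc1OC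
F6 | step 9 | (3R)-3-[(tert-butyldimethylsilyl)oxy]-3-(2-methoxy-4-methylphenyl)propanoyl chloride | ClC(=O)C[C@@H](O[Si](C)(C)C(C)(C)C)c1ccc(C)cc1OC
F7 | step 9 | (5R)-5-[(tert-butyldimethylsilyl)oxy]-2-diazo-5-(2-methoxy-4-methylphenyl)pentan-3-one | CC(=[N+]=[N-])C(=O)C[C@@H](O[Si](C)(C)C(C)(C)C)c1ccc(C)cc1OC
F8 | step 9 | norcaradiene valence isomer of F9 | COC1=CC(C)=C[C@@H]2[C@@]3(C)C(=O)C[C@@H](O[Si](C)(C)C(C)(C)C)[C@@]123
F9 | step 9 | (3R,8aR)-3-[(tert-butyldimethylsilyl)oxy]-4-methoxy-6,8a-dimethyl-3,8a-dihydroazulen-1(2H)-one | COC=1C=C(C)C=C[C@@]2(C)C(=O)C[C@@H](O[Si](C)(C)C(C)(C)C)C12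
F10 | step 9 | N-(tert-butyldimethylsilyl)hydrazone of F9 | COC=1C=C(C)C=C[C@@]2(C)C(=NN[Si](C)(C)C(C)(C)C)C[C@@H](O[Si](C)(C)C(C)(C)C)C12
F11 | step 9 | tert-butyl{[(1R,3aR)-8-methoxy-3a,6-dimethyl-1,2,3,3a-tetrahydroazulen-1-yl]oxy}dimethylsilane | COC=1C=C(C)C=C[C@@]2(C)CC[C@@H](O[Si](C)(C)C(C)(C)C)C12
F12 | step 9 | (1R,3aR)-8-methoxy-3a,6-dimethyl-1,2,3,3a-tetrahydroazulen-1-ol | COC=1C=C(C)C=C[C@@]2(C)CC[C@@H](O)C12
F13 | step 9 | (3aR)-8-methoxy-3a,6-dimethyl-2,3-dihydroazulen-1(3aH)-one | COC=1C=C(C)C=C[C@@]2(C)CCC(=O)C12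
F14 | step 9 | (1R,3aR)-8-methoxy-3a,6-dimethyl-1-(propan-2-yl)-1,2,3,3a-tetrahydroazulen-1-ol | COC=1C=C(C)C=C[C@@]2(C)CC[C@@](O)(C(C)C)C12
F15 | step 10 | (3R,8aR)-3-[(tert-butyldimethylsilyl)oxy]-4-methoxy-6,8a-dimethyl-3-(propan-2-yl)-1,2,3,8a-tetrahydroazulen-1-ol (carbinol epimers) | COC=1C=C(C)C=C[C@@]2(C)C(O)C[C@@](O[Si](C)(C)C(C)(C)C)(C(C)C)C12
F16 | step 10 | (3R,3aR,8aR)-3-[(tert-butyldimethylsilyl)oxy]-1-hydroxy-6,8a-dimethyl-3-(propan-2-yl)-2,3,3a,8a-tetrahydroazulen-4(1H)-one | O=C1C=C(C)C=C[C@@]2(C)C(O)C[C@@](O[Si](C)(C)C(C)(C)C)(C(C)C)[C@H]12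
F17 | step 10 | (3R,3aR,8aR)-1,3-dihydroxy-6,8a-dimethyl-3-(propan-2-yl)-2,3,3a,8a-tetrahydroazulen-4(1H)-one | O=C1C=C(C)C=C[C@@]2(C)C(O)C[C@@](O)(C(C)C)[C@H]12
F18 | step 10 | lithium C6–C9 dienolate of F19 | [Li+].[O-]C1=CC(C)=CC[C@@]2(C)C(O)C[C@@](O)(C(C)C)[C@H]12
F19 | step 10 | (3R,3aR,8aR)-1,3-dihydroxy-6,8a-dimethyl-3-(propan-2-yl)-2,3,3a,5,8,8a-hexahydroazulen-4(1H)-one | O=C1CC(C)=CC[C@@]2(C)C(O)C[C@@](O)(C(C)C)[C@H]12
F20 | step 10 | O-phenyl thionocarbonate of F19 at the secondary hydroxyl | O=C1CC(C)=CC[C@@]2(C)C(OC(=S)Oc3ccccc3)C[C@@](O)(C(C)C)[C@H]12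
F21 | step 11 | lithium C6–C9 dienolate of F22 | [Li+].[O-]C1=CC(C)=CC[C@@]2(C)CC[C@@](O[Si](C)(C)C(C)(C)C)(C(C)C)[C@H]12
F22 | step 11 | (3R,3aR,8aR)-3-[(tert-butyldimethylsilyl)oxy]-6,8a-dimethyl-3-(propan-2-yl)-2,3,3a,5,8,8a-hexahydroazulen-4(1H)-one | O=C1CC(C)=CC[C@@]2(C)CC[C@@](O[Si](C)(C)C(C)(C)C)(C(C)C)[C@H]12
F23 | step 11 | (3R,3aS,4S,8aR)-3-[(tert-butyldimethylsilyl)oxy]-6,8a-dimethyl-3-(propan-2-yl)-1,2,3,3a,4,5,8,8a-octahydroazulen-4-ol | O[C@H]1CC(C)=CC[C@@]2(C)CC[C@@](O[Si](C)(C)C(C)(C)C)(C(C)C)[C@H]12
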